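The route rests on disconnecting the benzylic ether bond O1–C2 of the pyran ring. An intramolecular Mitsunobu etherification closes the heterocycle (O1, C2, C3, C4, C4a, C8a) last and fixes C2 in one operation: the ring-A phenol oxygen displaces the activated carbinol on the ring-B benzylic carbon with inversion, turning an (R)-alcohol from asymmetric transfer hydrogenation into (2S). The precursor is an open-chain 1,3-diarylpropan-1-ol whose three C5 units still sit on oxygen as allyl ethers; these act as protecting groups, keep C2 unhindered during closure, and are shifted onto C6, C2′ and C5′ by Claisen rearrangements in the final step.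

Key step: step 6

Remark: C2 of the target is read as (S) (O1 > C1′ > C3 > H); locants are chroman O1, C2–C4, C4a, C5–C8, C8a and ring B C1′–C6′ (C1′ on C2).

**Step 1**
Reactants: 1 3,4-dihydroxyacetophenone
Product: 3 1-[3,4-bis(2-methylbut-3-yn-2-yloxy)phenyl]ethan-1-one, via mono(propargyl) ether 2 (not isolated)
Conditions: 3-chloro-3-methylbut-1-yne (3 equiv), K2CO3, KI, CuI (cat.), acetone, 55 °C
Reagents that add atoms: 3-chloro-3-methylbut-1-yne, C#CC(C)(C)Cl
Why: Copper-assisted SN1-type O-alkylation (a Williamson-type etherification through a copper acetylide/allenylidene) of both phenoxides by the tertiary propargylic chloride should give the bis(1,1-dimethylpropargyl) ether, a reaction established for catechols.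

**Step 2**
Reactants: 3 1-[3,4-bis(2-methylbut-3-yn-2-yloxy)phenyl]ethan-1-one
Product: 5 1-[3,4-bis(2-methylbut-3-en-2-yloxy)phenyl]ethan-1-one, via half-reduced enyne ether 4 (not isolated)
Conditions: H2 (1 atm), Lindlar catalyst, quinoline, EtOAc, rt
Reagents that add atoms: none
Why: Lindlar semi-hydrogenation should stop at the two terminal vinyl groups and leave the aryl ketone and the tertiary C–O bonds intact.

**Step 3**
Reactants: 6 2,4-dihydroxybenzaldehyde
Product: 7 2-hydroxy-4-[(3-methylbut-2-en-1-yl)oxy]benzaldehyde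
Conditions: prenyl bromide (1.05 equiv), K2CO3 (1.1 equiv), acetone, rt
Reagents that add atoms: prenyl bromide (1-bromo-3-methylbut-2-ene), CC(C)=CCBr
Why: In this Williamson etherification the 4-OH (para to the formyl group) is the more acidic phenol and the 2-OH is held in a hydrogen bond to the aldehyde, so one equivalent of base and bromide should alkylate O4 only.

**Step 4**
Reactants: 5 1-[3,4-bis(2-methylbut-3-en-2-yloxy)phenyl]ethan-1-one; 7 2-hydroxy-4-[(3-methylbut-2-en-1-yl)oxy]benzaldehyde
Product: 9 (2E)-1-[3,4-bis(2-methylbut-3-en-2-yloxy)phenyl]-3-{2-hydroxy-4-[(3-methylbut-2-en-1-yl)oxy]phenyl}prop-2-en-1-one, via β-hydroxy ketone 8 (not isolated)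
Conditions: KOH (aq.), EtOH, rt; AcOH to pH 6
Reagents that add atoms: none
Why: Claisen–Schmidt condensation of the methyl ketone enolate with the non-enolisable aldehyde followed by E1cB dehydration should give the thermodynamically favoured (E)-enone, and both kinds of allyl ether are inert to hydroxide.

**Step 5**
Reactants: 9 the (E)-chalcone
Product: 11 (1R)-1-[3,4-bis(2-methylbut-3-en-2-yloxy)phenyl]-3-{2-hydroxy-4-[(3-methylbut-2-en-1-yl)oxy]phenyl}propan-1-ol, via saturated ketone 10 (not isolated)
Conditions: RuCl[(R,R)-TsDPEN](p-cymene) (2 mol%), HCO2H/Et3N (1:1), EtOAc, 40 °C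
Reagents that add atoms: none
Why: In this Noyori–Ikariya asymmetric transfer hydrogenation the Ru–H species should first reduce the conjugated C=C (isolated alkenes are not touched) and then deliver hydride to one face of the aryl ketone, selected by the CH/π contact between the catalyst arene and ring B, so that the (R,R)-catalyst gives the (R)-carbinol in the same sense as for acetophenone.

**Step 6**
Reactants: 11 the (1R)-1,3-diarylpropan-1-ol
Product: 13 (2S)-2-[3,4-bis(2-methylbut-3-en-2-yloxy)phenyl]-7-[(3-methylbut-2-en-1-yl)oxy]-3,4-dihydro-2H-chromene, via oxyphosphonium phenoxide 12 (not isolated)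
Conditions: PPh3, DIAD, toluene, 0 °C → rt
Reagents that add atoms: none
Why: PPh3/DIAD turns the carbinol oxygen into an alkoxyphosphonium leaving group while the betaine deprotonates the ring-A phenol, and the phenoxide O1 then displaces triphenylphosphine oxide from the benzylic carbon in an intramolecular SN2 reaction. The closest known reaction type is the Mitsunobu cyclisation of 1-aryl-3-(2-hydroxyphenyl)propan-1-ols to flavans. The pyran ring (O1–C2–C3–C4–C4a–C8a) closes in the 6-exo-tet mode. C2 is the only new stereocentre and is controlled by the carbinol configuration: backside attack inverts the (R)-alcohol of step 5 to (2S). The step needs SN2 displacement to outrun ionisation to a benzylic cation and elimination to the styrene; this is secured by the absence of any ortho substituent on ring B at this stage (both prenyl groups are still on oxygen), by the two vicinal tert-alkoxy groups, which twist each other out of conjugation and donate poorly, and by the low-polarity medium at low temperature. Chemoselectivity is inherent because 11 holds a single phenol and no other nucleophile.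

**Step 7**
Reactants: 13 the (2S)-tris(allyl ether) flavan
Product: 16 4-[(2S)-7-hydroxy-6-(2-methylbut-3-en-2-yl)-3,4-dihydro-2H-chromen-2-yl]-3,6-bis(3-methylbut-2-en-1-yl)benzene-1,2-diol, via ring-B bis(trimethylsilyl) ether 14 (not isolated), via tris(trimethylsilyl) ether 15 (not isolated)
Conditions: BSA (N,O-bis(trimethylsilyl)acetamide, 4 equiv), PhNEt2, 130 °C then 190 °C (sealed tube, Ar); then MeOH, citric acid (cat.), rt
Reagents that add atoms: none
Why: Three aromatic Claisen [3,3] rearrangements should occur in sequence: at 130 °C each tert-allyl ether on ring B delivers its CH2 terminus to its only free ortho carbon (O4′ to C5′, O3′ to C2′), at 190 °C the prenyl ether delivers its CMe2 terminus to C6 and not to C8, which is wedged between O1 and O7, and in situ silylation keeps the liberated phenols masked (above all O4′, which could open the pyran ring through a para-quinone methide) until the mild methanolysis, so that C2 is not touched.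

**Compound list**

1 | 3,4-dihydroxyacetophenone | CC(=O)c1ccc(O)c(O)c1 | starting material
2 | 1-[3-hydroxy-4-(2-methylbut-3-yn-2-yloxy)phenyl]ethan-1-one (formed in situ) | CC(=O)c1ccc(OC(C)(C)C#C)c(O)c1 | intermediate
3 | 1-[3,4-bis(2-methylbut-3-yn-2-yloxy)phenyl]ethan-1-one | CC(=O)c1ccc(OC(C)(C)C#C)c(OC(C)(C)C#C)c1 | intermediate
4 | 1-[4-(2-methylbut-3-en-2-yloxy)-3-(2-methylbut-3-yn-2-yloxy)phenyl]ethan-1-one (formed in situ) | CC(=O)c1ccc(OC(C)(C)C=C)c(OC(C)(C)C#C)c1 | intermediate
5 | 1-[3,4-bis(2-methylbut-3-en-2-yloxy)phenyl]ethan-1-one | CC(=O)c1ccc(OC(C)(C)C=C)c(OC(C)(C)C=C)c1 | intermediate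
6 | 2,4-dihydroxybenzaldehyde | O=Cc1ccc(O)cc1O | starting material
7 | 2-hydroxy-4-[(3-methylbut-2-en-1-yl)oxy]benzaldehyde | O=Cc1ccc(OCC=C(C)C)cc1O | intermediate
8 | 1-[3,4-bis(2-methylbut-3-en-2-yloxy)phenyl]-3-hydroxy-3-{2-hydroxy-4-[(3-methylbut-2-en-1-yl)oxy]phenyl}propan-1-one, racemic aldol adduct (formed in situ) | O=C(CC(O)c1ccc(OCC=C(C)C)cc1O)c1ccc(OC(C)(C)C=C)c(OC(C)(C)C=C)c1 | intermediate
9 | (2E)-1-[3,4-bis(2-methylbut-3-en-2-yloxy)phenyl]-3-{2-hydroxy-4-[(3-methylbut-2-en-1-yl)oxy]phenyl}prop-2-en-1-one | O=C(/C=C/c1ccc(OCC=C(C)C)cc1O)c1ccc(OC(C)(C)C=C)c(OC(C)(C)C=C)c1 | intermediate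
10 | 1-[3,4-bis(2-methylbut-3-en-2-yloxy)phenyl]-3-{2-hydroxy-4-[(3-methylbut-2-en-1-yl)oxy]phenyl}propan-1-one (formed in situ) | O=C(CCc1ccc(OCC=C(C)C)cc1O)c1ccc(OC(C)(C)C=C)c(OC(C)(C)C=C)c1 | intermediate
11 | (1R)-1-[3,4-bis(2-methylbut-3-en-2-yloxy)phenyl]-3-{2-hydroxy-4-[(3-methylbut-2-en-1-yl)oxy]phenyl}propan-1-ol | O[C@H](CCc1ccc(OCC=C(C)C)cc1O)c1ccc(OC(C)(C)C=C)c(OC(C)(C)C=C)c1 | intermediate
12 | (R)-alkoxytriphenylphosphonium phenoxide zwitterion derived from 11 (formed in situ) | [O-]c1cc(OCC=C(C)C)ccc1CC[C@@H](O[P+](c1ccccc1)(c1ccccc1)c1ccccc1)c1ccc(OC(C)(C)C=C)c(OC(C)(C)C=C)c1 | intermediate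
13 | (2S)-2-[3,4-bis(2-methylbut-3-en-2-yloxy)phenyl]-7-[(3-methylbut-2-en-1-yl)oxy]-3,4-dihydro-2H-chromene | CC(C)=CCOc1ccc2c(c1)O[C@H](c1ccc(OC(C)(C)C=C)c(OC(C)(C)C=C)c1)CC2 | intermediate
14 | (2S)-2-[2,5-bis(3-methylbut-2-en-1-yl)-3,4-bis(trimethylsilyloxy)phenyl]-7-[(3-methylbut-2-en-1-yl)oxy]-3,4-dihydro-2H-chromene (formed in situ) | CC(C)=CCOc1ccc2c(c1)O[C@H](c1cc(CC=C(C)C)c(O[Si](C)(C)C)c(O[Si](C)(C)C)c1CC=C(C)C)CC2 | intermediate
15 | tris(trimethylsilyl) ether of 16 (formed in situ) | C=CC(C)(C)c1cc2c(cc1O[Si](C)(C)C)O[C@H](c1cc(CC=C(C)C)c(O[Si](C)(C)C)c(O[Si](C)(C)C)c1CC=C(C)C)CC2 | intermediate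
16 | 4-[(2S)-7-hydroxy-6-(2-methylbut-3-en-2-yl)-3,4-dihydro-2H-chromen-2-yl]-3,6-bis(3-methylbut-2-en-1-yl)benzene-1,2-diol (CNP0118330.1) | C=CC(C)(C)c1cc2c(cc1O)O[C@H](c1cc(CC=C(C)C)c(O)c(O)c1CC=C(C)C)CC2 | target

**Totals**

Total step count: 7.
Longest linear sequence: 6 steps (1 → 3 → 5 → 9 → 11 → 13 → 16); the aldehyde branch (6 → 7) joins at step 4.

**Steps most likely to fail**

1. Step 7. Three processes may intrude. The ring-A shift may form the C–C bond at C8 instead of C6. An ipso-rearranged ring-B dienone may be captured by intramolecular Diels–Alder reaction with the neighbouring allyl ether. The long exposure to 190 °C may degrade the product. The fallback sets out from aldehyde 7 and comes back to the route at 16; it moves the ring-A rearrangement to the aldehyde stage, so that the last step needs only about 125 °C. Silylation of 7 (TBSCl, imidazole, DMF) would give 2-[(tert-butyldimethylsilyl)oxy]-4-[(3-methylbut-2-en-1-yl)oxy]benzaldehyde F1. Heating F1 in PhNEt2 at 190 °C would give 2-[(tert-butyldimethylsilyl)oxy]-4-hydroxy-5-(2-methylbut-3-en-2-yl)benzaldehyde F2, the bulky silyloxy group shielding C3. Condensation of F2 with ketone 5 under the KOH conditions of step 4, which also cleave the silyl ether, would give the 2,4-dihydroxychalcone F3. Transfer hydrogenation as in step 5 would give the (R)-alcohol F4. Mitsunobu closure as in step 6 would give the 7-hydroxy-6-(2-methylbut-3-en-2-yl)flavan bis(tert-allyl ether) F5; the C7 phenol is hindered by its tert-alkyl neighbour and can react only intermolecularly. Only the two ring-B ethers would then be rearranged (BSA, toluene, 125 °C; then MeOH, citric acid) to 16.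

2. Step 6. The oxyphosphonium ion may ionise in part (SN1) and erode the enantiomeric purity, or eliminate to the styrene. The fallback sets out from ketone 5 and comes back at 13; it closes the same ring at the aryl carbon C8a, so the stereocentre is not a reaction centre and is retained. 2-Bromo-4-hydroxybenzaldehyde F6 (purchased) would be alkylated (prenyl bromide, K2CO3, acetone) to 2-bromo-4-[(3-methylbut-2-en-1-yl)oxy]benzaldehyde F7. Claisen–Schmidt condensation of F7 with 5 would give the bromochalcone F8. Transfer hydrogenation with the (S,S)-catalyst would give the (S)-bromo alcohol F9. Copper-catalysed intramolecular Ullmann-type O-arylation (CuI, 3,4,7,8-tetramethyl-1,10-phenanthroline, Cs2CO3, toluene, 90 °C) would then form the O1–C8a bond and give 13.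

3. Step 5. 1,2-Reduction of the electron-rich enone to a labile allylic alcohol may compete with conjugate reduction, or the tert-allyl ethers may suffer acidolysis during the long one-pot reaction. The fallback sets out from chalcone 9 and comes back at 11; it separates the two reductions. Conjugate reduction with sodium dithionite (Na2S2O4, NaHCO3, dioxane/H2O, 60 °C) would give ketone 10, now isolated. Corey–Bakshi–Shibata reduction ((S)-Me-CBS, catecholborane, toluene, −78 °C; catecholborane does not hydroborate the vinyl groups at this temperature) would give 11. No compound outside the list is made (F0).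

**Further compounds**

F1 | step 7 | 2-[(tert-butyldimethylsilyl)oxy]-4-[(3-methylbut-2-en-1-yl)oxy]benzaldehyde | O=Cc1ccc(OCC=C(C)C)cc1O[Si](C)(C)C(C)(C)C
F2 | step 7 | 2-[(tert-butyldimethylsilyl)oxy]-4-hydroxy-5-(2-methylbut-3-en-2-yl)benzaldehyde | O=Cc1cc(C(C)(C)C=C)c(O)cc1O[Si](C)(C)C(C)(C)C
F3 | step 7 | (2E)-1-[3,4-bis(2-methylbut-3-en-2-yloxy)phenyl]-3-[2,4-dihydroxy-5-(2-methylbut-3-en-2-yl)phenyl]prop-2-en-1-one | O=C(/C=C/c1cc(C(C)(C)C=C)c(O)cc1O)c1ccc(OC(C)(C)C=C)c(OC(C)(C)C=C)c1
F4 | step 7 | (1R)-1-[3,4-bis(2-methylbut-3-en-2-yloxy)phenyl]-3-[2,4-dihydroxy-5-(2-methylbut-3-en-2-yl)phenyl]propan-1-ol | O[C@H](CCc1cc(C(C)(C)C=C)c(O)cc1O)c1ccc(OC(C)(C)C=C)c(OC(C)(C)C=C)c1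
F5 | step 7 | (2S)-2-[3,4-bis(2-methylbut-3-en-2-yloxy)phenyl]-6-(2-methylbut-3-en-2-yl)-3,4-dihydro-2H-chromen-7-ol | C=CC(C)(C)c1cc2c(cc1O)O[C@H](c1ccc(OC(C)(C)C=C)c(OC(C)(C)C=C)c1)CC2
F6 | step 6 | 2-bromo-4-hydroxybenzaldehyde (purchased) | O=Cc1ccc(O)cc1Br
F7 | step 6 | 2-bromo-4-[(3-methylbut-2-en-1-yl)oxy]benzaldehyde | O=Cc1ccc(OCC=C(C)C)cc1Br
F8 | step 6 | (2E)-1-[3,4-bis(2-methylbut-3-en-2-yloxy)phenyl]-3-{2-bromo-4-[(3-methylbut-2-en-1-yl)oxy]phenyl}prop-2-en-1-one | O=C(/C=C/c1ccc(OCC=C(C)C)cc1Br)c1ccc(OC(C)(C)C=C)c(OC(C)(C)C=C)c1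
F9 | step 6 | (1S)-1-[3,4-bis(2-methylbut-3-en-2-yloxy)phenyl]-3-{2-bromo-4-[(3-methylbut-2-en-1-yl)oxy]phenyl}propan-1-ol | O[C@@H](CCc1ccc(OCC=C(C)C)cc1Br)c1ccc(OC(C)(C)C=C)c(OC(C)(C)C=C)c1
F0 | step 5 | none | none
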